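**Plan**

1. Numbering: ring A (five-membered) = C1 [ring-fusion C(CH3)], C2 [CH–OAc], C3 [CH2], C4 [C(OH)(i-Pr)], C5 [ring-fusion CH]; ring B (seven-membered) = C1, C5, C6 [CH–O-anisoyl], C7 [CH2], C8 [C(CH3)] and C9 [CH] (epoxide), C10 [CH2]. α is the face of H-5, β the face of the C1 methyl.
2. Retrosynthesis: epoxide → C8=C9 alkene; C2 and C6 esters → alcohols; alkene and C6 carbinol → ring-B 6,9-dione. The C7–C8 bond of ring B is then cut. This is possible because C6 and C9 both bear oxygen and sit 1,4 to each other across C7–C8, so C7 and C8 are each the α-carbon of one carbonyl and can be joined by oxidising two enol ethers.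
3. Further cuts: C9–C8 and C6–C7 (Grignard additions), C1–C10 (malonate conjugate addition tethered through O-2), C1=C5 of ring A (aldol condensation), back to the cyclohexene of (R)-terpinen-4-ol.
4. Forward order: oxygenate and ring-contract terpinen-4-ol to ring A, build the quaternary C1 through a cis-fused lactone, install the methyl and ethyl ketones, close ring B last through C7–C8, then adjust oxidation levels and acyl groups.
5. Stereochemistry: C4 from (R)-terpinen-4-ol; C2 by a reduction directed by the C4 hydroxyl; C1 by delivery from the O-2 tether; C5 by equilibration to the exo aldehyde; C6 by a second C4-hydroxyl-directed reduction; the epoxide by peracid attack anti to the C1 methyl.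

Key step: step 14

Remark: (R)-(−)-terpinen-4-ol is taken as available in enantiomerically pure form; the configuration of the C6 carbinol before its oxidation and of C8 in the ring-B dione is of no consequence, because both carbons become trigonal later.

**Route**

Step 1
Reactants: 1 (R)-(−)-terpinen-4-ol
Product: 3 (S)-5-hydroxy-5-isopropyl-2-methylcyclohex-2-en-1-one, via allylic alcohol mixture 2 (not isolated)
Conditions: SeO2 (0.5 equiv), t-BuOOH, CH2Cl2, rt; aqueous work-up; then MnO2, CH2Cl2, rt
Reagents that add atoms: selenium dioxide O=[Se]=O (catalytic oxygen carrier); tert-butyl hydroperoxide CC(C)(C)OO (terminal oxygen source)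
Why: Riley allylic oxidation (ene reaction of SeO2 at the alkene CH, then [2,3]-sigmatropic shift) should place oxygen on the ring CH2 next to the methyl-bearing alkene carbon without moving the double bond, and MnO2 then oxidises only the allylic carbinol, merging both carbinol epimers into one enone while the tertiary carbinol centre stays untouched.

Step 2
Reactants: 3 (S)-5-hydroxy-5-isopropyl-2-methylcyclohex-2-en-1-one
Product: 4 (1R,5S)-5-isopropyl-2-methylcyclohex-2-ene-1,5-diol
Conditions: Me4NBH(OAc)3, MeCN/AcOH 1:1, −30 °C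
Reagents that add atoms: none
Why: Evans–Saksena directed reduction: the tertiary hydroxyl exchanges onto boron and delivers hydride to the carbonyl face on its own side, which should give the 1,3-anti (trans) diol and so set the future C2 as (R).

Step 3
Reactants: 4 (1R,5S)-5-isopropyl-2-methylcyclohex-2-ene-1,5-diol
Product: 5 (1R,5S)-5-isopropyl-2-methyl-1,5-bis(triethylsilyloxy)cyclohex-2-ene
Conditions: Et3SiOTf (2.5 equiv), 2,6-lutidine, CH2Cl2, −78 → 0 °C
Reagents that add atoms: triethylsilyl triflate CC[Si](CC)(CC)OS(=O)(=O)C(F)(F)F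
Why: silyl ether formation with a silyl triflate covers both the secondary allylic and the hindered tertiary hydroxyl, so that neither can form lactols or be eliminated during the ring contraction.

Step 4
Reactants: 5 (1R,5S)-5-isopropyl-2-methyl-1,5-bis(triethylsilyloxy)cyclohex-2-ene
Product: 7 (3R,5S)-5-isopropyl-2-methyl-3,5-bis(triethylsilyloxy)cyclopent-1-ene-1-carbaldehyde, via keto aldehyde 6 (not isolated)
Conditions: O3, CH2Cl2, −78 °C; Me2S, −78 °C → rt; then Bn2NH·CF3CO2H (20 mol %), toluene, 50 °C
Reagents that add atoms: ozone [O-][O+]=O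
Why: ozonolysis of the trisubstituted alkene followed by amine-salt-catalysed intramolecular aldol condensation (enamine of the aldehyde onto the methyl ketone, five-membered ring) should give ring A as the C1=C5 enal; no stereocentre is formed or disturbed.

Step 5
Reactants: 7 (3R,5S)-5-isopropyl-2-methyl-3,5-bis(triethylsilyloxy)cyclopent-1-ene-1-carbaldehyde
Product: 8 (3R,5S)-3-hydroxy-5-isopropyl-2-methyl-5-(triethylsilyloxy)cyclopent-1-ene-1-carbaldehyde (2α-hydroxy enal)
Conditions: AcOH/THF/H2O 3:1:1, rt
Reagents that add atoms: none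
Why: selective acid-catalysed desilylation: the secondary allylic silyl ether at C2 is hydrolysed much faster than the tertiary one at C4, which is shielded by the isopropyl group.

Step 6
Reactants: 8 2α-hydroxy enal; 9 methyl malonyl chloride
Product: 10 methyl malonate ester of 8 at O-2
Conditions: pyridine, CH2Cl2, 0 °C
Reagents that add atoms: methyl malonyl chloride (9) COC(=O)CC(Cl)=O
Why: esterification of the secondary allylic alcohol with an acid chloride attaches the nucleophilic tether on the α face.

Step 7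
Reactants: 10 methyl malonate ester of 8
Product: 11 cis-fused γ-lactone aldehyde bearing CO2Me at C10
Conditions: Cs2CO3 (0.3 equiv), MeCN, 0 °C → rt
Reagents that add atoms: none
Why: intramolecular Michael addition (5-exo-trig) of the malonate carbon to C1 of the enal: the O-2 tether reaches only the α face, so C10 is delivered α and the C1 methyl ends β (cis-fused lactone), and the C5 formyl group equilibrates through its enol to the exo β position, trans to C10.

Step 8
Reactants: 11 lactone aldehyde bearing CO2Me at C10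
Product: 12 cis-fused γ-lactone aldehyde
Conditions: LiCl, H2O, DMSO, 130 °C
Reagents that add atoms: none
Why: Krapcho dealkoxycarbonylation removes the methyl ester by chloride attack on the O-methyl group and loss of CO2 under neutral conditions, leaving the lactone and the thermodynamic C5 configuration.

Step 9
Reactants: 12 cis-fused γ-lactone aldehyde; 13 methylmagnesium bromide
Product: 15 trimethylsilyl ether of the C6 methyl carbinol lactone, via bromomagnesium alkoxide 14 (not isolated)
Conditions: MeMgBr (1.2 equiv), THF, −78 °C; then Me3SiCl, Et3N, −78 → 0 °C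
Reagents that add atoms: methylmagnesium bromide (13) C[Mg]Br; chlorotrimethylsilane C[Si](C)(C)Cl
Why: Grignard addition to the aldehyde, which is far more electrophilic than the lactone at −78 °C, with silylation of the alkoxide in the same flask so that it cannot translactonise; the C6 configuration does not matter because the carbinol is oxidised in step 12.

Step 10
Reactants: 15 trimethylsilyl ether of the C6 methyl carbinol lactone
Product: 17 C2-triisopropylsilyloxy Weinreb amide, via hydroxy Weinreb amide 16 (not isolated)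
Conditions: MeNH(OMe)·HCl, i-PrMgCl, THF, −20 → 0 °C; crude product, then i-Pr3SiOTf, 2,6-lutidine, CH2Cl2, 0 °C → rt
Reagents that add atoms: N,O-dimethylhydroxylamine hydrochloride CNOC.Cl; triisopropylsilyl triflate CC(C)[Si](OS(=O)(=O)C(F)(F)F)(C(C)C)C(C)C
Why: Weinreb aminolysis of the lactone by the chloromagnesium amide, followed at once by silyl triflate protection of the freed C2 hydroxyl, which prevents relactonisation.

Step 11
Reactants: 17 C2-triisopropylsilyloxy Weinreb amide; 18 ethylmagnesium bromide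
Product: 20 hydroxy ethyl ketone, via silyl ether ketone 19 (not isolated)
Conditions: EtMgBr, THF, 0 °C; aqueous NH4Cl; then citric acid, MeOH, 0 °C
Reagents that add atoms: ethylmagnesium bromide (18) CC[Mg]Br
Why: Weinreb ketone synthesis (the chelated tetrahedral intermediate prevents over-addition), followed by mild acidic methanolysis that removes only the trimethylsilyl ether.

Step 12
Reactants: 20 hydroxy ethyl ketone
Product: 21 methyl ketone/ethyl ketone (1,5-diketone)
Conditions: Dess–Martin periodinane, NaHCO3, CH2Cl2, rt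
Reagents that add atoms: none
Why: Dess–Martin oxidation of the secondary alcohol under buffered conditions avoids base, which could close the 1,5-diketone by aldol reaction or epimerise C5.

Step 13
Reactants: 21 methyl ketone/ethyl ketone
Product: 22 bis(trimethylsilyl enol ether), C6=C7 and (Z)-C8=C9
Conditions: Me3SiOTf (3 equiv), Et3N (5 equiv), CH2Cl2, 0 °C; pentane extraction, used crude
Reagents that add atoms: trimethylsilyl triflate C[Si](C)(C)OS(=O)(=O)C(F)(F)F
Why: soft enolisation with silyl triflate and amine forms no free enolate: the methyl ketone can lose only a C7 proton because H-5 is buried between two fully substituted carbons, and the ethyl ketone should lose a C8 proton in preference to the neopentyl C10 protons, giving the (Z)-enol ether.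

Step 14
Reactants: 22 bis(trimethylsilyl enol ether)
Product: 23 ring-B 6,9-dione (2α-OSi(i-Pr)3, 4β-OSiEt3, 5α-H, 8-methyl)
Conditions: undivided cell, reticulated vitreous carbon anode, Pt cathode, constant current (8 mA, 2.2 F/mol), 0.1 M LiClO4 in MeOH/CH2Cl2 1:4, 2,6-lutidine (6 equiv), rt
Reagents that add atoms: none
Why: Proposed new method: one-electron oxidation at the anode of the more electron-rich trisubstituted C8=C9 silyl enol ether should give a radical cation that is electrophilic at C8 and is captured by C7 of the C6=C7 silyl enol ether; a second electron transfer and loss of both trimethylsilyl groups to methanol then leave the 6,9-dione. The closest known reaction types are anodic enol ether–enol ether cyclisations to five- and six-membered rings, the anodic silyl enol ether–furan cyclisation to a seven-membered ring, and the chemical oxidative coupling of bis(silyl enol ethers) with (NH4)2Ce(NO3)6. Ring B closes in a 7-endo-trig mode with respect to both enol ether double bonds, each of which becomes a ring bond. The new stereocentre C8 is under no reliable control (the 8α-methyl epimer is drawn as the one expected after equilibration through the C9 enol) and is erased in step 19. The step needs C–C bond formation to outrun methanol capture and protodesilylation: the two chains are held trans on ring A between the fully substituted C1 and C4, which restricts their rotamers and keeps C7 near C8, 2,6-lutidine buffers the anolyte, and because either radical cation leads to the same C7–C8 bond no selectivity between the two enol ethers is required.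

Step 15
Reactants: 23 ring-B 6,9-dione
Product: 24 4β-hydroxy-6,9-dione
Conditions: HF·pyridine, pyridine, THF, 0 °C → rt
Reagents that add atoms: none
Why: fluoride-mediated desilylation under buffered conditions should remove the triethylsilyl ether at C4 while the much bulkier triisopropylsilyl ether at C2 stays.

Step 16
Reactants: 24 4β-hydroxy-6,9-dione
Product: 25 4β,6α-dihydroxy-9-ketone
Conditions: Me4NBH(OAc)3, MeCN/AcOH 1:1, −20 °C
Reagents that add atoms: none
Why: Evans–Saksena directed reduction: only the C6 ketone has a neighbouring free hydroxyl, so it alone is reduced, and hydride delivered from the β-oriented C4–O–B unit to the β face should give the 6α-alcohol (1,3-anti to O-4, H-6 trans to H-5).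

Step 17
Reactants: 25 4β,6α-dihydroxy-9-ketone; 26 4-methoxybenzoyl chloride
Product: 27 6α-(4-methoxybenzoate) 9-ketone
Conditions: DMAP, Et3N, CH2Cl2, rt → 40 °C
Reagents that add atoms: 4-methoxybenzoyl chloride (26) COc1ccc(cc1)C(Cl)=O
Why: DMAP-catalysed esterification of the only secondary hydroxyl; the tertiary C4 hydroxyl is too hindered to be acylated.

Step 18
Reactants: 27 6α-(4-methoxybenzoate) 9-ketone
Product: 28 9-alcohol (hydroxyl cis to the C8 methyl)
Conditions: LiBH(s-Bu)3 (L-Selectride), THF, −78 °C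
Reagents that add atoms: none
Why: reduction with a bulky hydride at −78 °C leaves the aromatic ester alone and should attack anti to the adjacent C8 methyl, giving the alcohol cis to that methyl so that H-8 lies anti to the future leaving group.

Step 19
Reactants: 28 9-alcohol
Product: 30 C8=C9 alkene, via C9 mesylate 29 (not isolated)
Conditions: MsCl, Et3N, CH2Cl2, 0 °C; then DBU, toluene, 90 °C
Reagents that add atoms: none
Why: mesylation of the only secondary hydroxyl and E2 elimination: the anti-periplanar H-8 should be removed in preference to the crowded neopentyl C10 hydrogens (Zaitsev orientation), giving the trisubstituted C8=C9 alkene, which cannot move into conjugation because C6 is already an ester.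

Step 20
Reactants: 30 C8=C9 alkene
Product: 31 2α,4β-diol 6α-(4-methoxybenzoate)
Conditions: Bu4NF, THF, rt → 40 °C
Reagents that add atoms: none
Why: fluoride desilylation of the triisopropylsilyl ether frees the C2 hydroxyl once no ketone remains with which it could form a hemiketal.

Step 21
Reactants: 31 2α,4β-diol 6α-(4-methoxybenzoate); 32 acetic anhydride
Product: 33 2α-acetate
Conditions: pyridine, DMAP (cat.), CH2Cl2, 0 °C → rt
Reagents that add atoms: acetic anhydride (32) CC(=O)OC(C)=O
Why: acetylation (esterification) of the secondary C2 hydroxyl; the tertiary C4 hydroxyl does not react under these mild conditions.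

Step 22
Reactants: 33 2α-acetate
Product: 34 CNP0317703.1 (target)
Conditions: m-CPBA, NaHCO3, CH2Cl2, 0 °C
Reagents that add atoms: m-chloroperbenzoic acid OOC(=O)c1cccc(Cl)c1
Why: Prilezhaev epoxidation: the peracid should approach the trisubstituted alkene from the α face, opposite the axial C1 methyl that screens the β face of ring B, giving the 8α,9α-epoxide.

**Compound list**

1 | (R)-(−)-terpinen-4-ol, (R)-1-isopropyl-4-methylcyclohex-3-en-1-ol | CC1=CC[C@@](O)(C(C)C)CC1 | starting material
2 | (5S)-5-isopropyl-2-methylcyclohex-2-ene-1,5-diol, both C1 epimers, not isolated | CC1=CC[C@@](O)(C(C)C)CC1O | intermediate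
3 | (S)-5-hydroxy-5-isopropyl-2-methylcyclohex-2-en-1-one | CC1=CC[C@@](O)(C(C)C)CC1=O | intermediate
4 | (1R,5S)-5-isopropyl-2-methylcyclohex-2-ene-1,5-diol (hydroxyls trans) | CC1=CC[C@@](O)(C(C)C)C[C@H]1O | intermediate
5 | (1R,5S)-5-isopropyl-2-methyl-1,5-bis(triethylsilyloxy)cyclohex-2-ene | CC1=CC[C@@](O[Si](CC)(CC)CC)(C(C)C)C[C@H]1O[Si](CC)(CC)CC | intermediate
6 | (3R,5R)-3-isopropyl-6-oxo-3,5-bis(triethylsilyloxy)heptanal, not isolated | CC(=O)[C@H](O[Si](CC)(CC)CC)C[C@](O[Si](CC)(CC)CC)(C(C)C)CC=O | intermediate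
7 | (3R,5S)-5-isopropyl-2-methyl-3,5-bis(triethylsilyloxy)cyclopent-1-ene-1-carbaldehyde (ring A; 2α- and 4β-silyloxy) | CC1=C(C=O)[C@@](O[Si](CC)(CC)CC)(C(C)C)C[C@H]1O[Si](CC)(CC)CC | intermediate
8 | (3R,5S)-3-hydroxy-5-isopropyl-2-methyl-5-(triethylsilyloxy)cyclopent-1-ene-1-carbaldehyde (2α-hydroxy enal) | CC1=C(C=O)[C@@](O[Si](CC)(CC)CC)(C(C)C)C[C@H]1O | intermediate
9 | methyl malonyl chloride (methyl 3-chloro-3-oxopropanoate) | COC(=O)CC(Cl)=O | starting material
10 | (1R,4S)-3-formyl-4-isopropyl-2-methyl-4-(triethylsilyloxy)cyclopent-2-en-1-yl methyl malonate | CC1=C(C=O)[C@@](O[Si](CC)(CC)CC)(C(C)C)C[C@H]1OC(=O)CC(=O)OC | intermediate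
11 | cis-fused γ-lactone (O-2α–C9(=O)–C10–C1α) on ring A with 1β-CH3, 4β-OSiEt3, 4α-i-Pr, 5β-CHO and CO2Me at C10 (C10 epimers) | O=C[C@@H]1[C@@](O[Si](CC)(CC)CC)(C(C)C)C[C@H]2OC(=O)C(C(=O)OC)[C@@]12C | intermediate
12 | cis-fused γ-lactone aldehyde: as 11 with C10 = CH2 | O=C[C@@H]1[C@@](O[Si](CC)(CC)CC)(C(C)C)C[C@H]2OC(=O)C[C@@]12C | intermediate
13 | methylmagnesium bromide | C[Mg]Br | starting material
14 | bromomagnesium alkoxide of the C6 methyl carbinol lactone (C6 epimers), not isolated | CC(O[Mg]Br)[C@@H]1[C@@](O[Si](CC)(CC)CC)(C(C)C)C[C@H]2OC(=O)C[C@@]12C | intermediate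
15 | lactone with 5β-CH(OSiMe3)CH3 (C6 epimers), otherwise as 12 | CC(O[Si](C)(C)C)[C@@H]1[C@@](O[Si](CC)(CC)CC)(C(C)C)C[C@H]2OC(=O)C[C@@]12C | intermediate
16 | ring A with 1α-CH2C(=O)N(OMe)Me, 1β-CH3, 2α-OH, 4β-OSiEt3, 4α-i-Pr, 5β-CH(OSiMe3)CH3, not isolated | CON(C)C(=O)C[C@]1(C)[C@H](O)C[C@](O[Si](CC)(CC)CC)(C(C)C)[C@H]1C(C)O[Si](C)(C)C | intermediate
17 | as 16 with 2α-OSi(i-Pr)3 | CON(C)C(=O)C[C@]1(C)[C@H](O[Si](C(C)C)(C(C)C)C(C)C)C[C@](O[Si](CC)(CC)CC)(C(C)C)[C@H]1C(C)O[Si](C)(C)C | intermediate
18 | ethylmagnesium bromide | CC[Mg]Br | starting material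
19 | ring A with 1α-CH2C(=O)CH2CH3, 2α-OSi(i-Pr)3, 4β-OSiEt3, 5β-CH(OSiMe3)CH3, not isolated | CCC(=O)C[C@]1(C)[C@H](O[Si](C(C)C)(C(C)C)C(C)C)C[C@](O[Si](CC)(CC)CC)(C(C)C)[C@H]1C(C)O[Si](C)(C)C | intermediate
20 | as 19 with 5β-CH(OH)CH3 (C6 epimers) | CCC(=O)C[C@]1(C)[C@H](O[Si](C(C)C)(C(C)C)C(C)C)C[C@](O[Si](CC)(CC)CC)(C(C)C)[C@H]1C(C)O | intermediate
21 | ring A with 1α-CH2C(=O)CH2CH3, 5β-C(=O)CH3, 1β-CH3, 2α-OSi(i-Pr)3, 4β-OSiEt3, 4α-i-Pr | CCC(=O)C[C@]1(C)[C@H](O[Si](C(C)C)(C(C)C)C(C)C)C[C@](O[Si](CC)(CC)CC)(C(C)C)[C@H]1C(C)=O | intermediate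
22 | bis(trimethylsilyl enol ether) of 21: C6(OSiMe3)=C7H2 on C5 and (Z)-C9(OSiMe3)=C8H–CH3 on C10 | C/C=C(\O[Si](C)(C)C)C[C@]1(C)[C@H](O[Si](C(C)C)(C(C)C)C(C)C)C[C@](O[Si](CC)(CC)CC)(C(C)C)[C@H]1C(=C)O[Si](C)(C)C | intermediate
23 | trans-fused ring A/ring B 6,9-dione: 1β-CH3, 2α-OSi(i-Pr)3, 4β-OSiEt3, 4α-i-Pr, 5α-H, 8α-CH3 | O=C1C[C@H](C)C(=O)C[C@]2(C)[C@H](O[Si](C(C)C)(C(C)C)C(C)C)C[C@](O[Si](CC)(CC)CC)(C(C)C)[C@@H]12 | intermediate
24 | as 23 with 4β-OH | O=C1C[C@H](C)C(=O)C[C@]2(C)[C@H](O[Si](C(C)C)(C(C)C)C(C)C)C[C@](O)(C(C)C)[C@@H]12 | intermediate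
25 | 4β,6α-dihydroxy-9-ketone, 2α-OSi(i-Pr)3 | O[C@@H]1C[C@H](C)C(=O)C[C@]2(C)[C@H](O[Si](C(C)C)(C(C)C)C(C)C)C[C@](O)(C(C)C)[C@@H]12 | intermediate
26 | 4-methoxybenzoyl chloride (p-anisoyl chloride) | COc1ccc(cc1)C(Cl)=O | starting material
27 | 6α-(4-methoxybenzoyloxy)-4β-hydroxy-9-ketone, 2α-OSi(i-Pr)3 | COc1ccc(cc1)C(=O)O[C@@H]1C[C@H](C)C(=O)C[C@]2(C)[C@H](O[Si](C(C)C)(C(C)C)C(C)C)C[C@](O)(C(C)C)[C@@H]12 | intermediate
28 | as 27 with 9α-OH cis to the 8α-CH3 | COc1ccc(cc1)C(=O)O[C@@H]1C[C@H](C)[C@H](O)C[C@]2(C)[C@H](O[Si](C(C)C)(C(C)C)C(C)C)C[C@](O)(C(C)C)[C@@H]12 | intermediate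
29 | 9α-methanesulfonate of 28, not isolated | COc1ccc(cc1)C(=O)O[C@@H]1C[C@H](C)[C@H](OS(C)(=O)=O)C[C@]2(C)[C@H](O[Si](C(C)C)(C(C)C)C(C)C)C[C@](O)(C(C)C)[C@@H]12 | intermediate
30 | C8=C9 alkene with 6α-(4-methoxybenzoyloxy), 4β-OH, 2α-OSi(i-Pr)3 | COc1ccc(cc1)C(=O)O[C@@H]1CC(C)=CC[C@]2(C)[C@H](O[Si](C(C)C)(C(C)C)C(C)C)C[C@](O)(C(C)C)[C@@H]12 | intermediate
31 | as 30 with 2α-OH | COc1ccc(cc1)C(=O)O[C@@H]1CC(C)=CC[C@]2(C)[C@H](O)C[C@](O)(C(C)C)[C@@H]12 | intermediate
32 | acetic anhydride | CC(=O)OC(C)=O | starting material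
33 | as 30 with 2α-OAc | COc1ccc(cc1)C(=O)O[C@@H]1CC(C)=CC[C@]2(C)[C@H](OC(C)=O)C[C@](O)(C(C)C)[C@@H]12 | intermediate
34 | CNP0317703.1: 2α-acetoxy-6α-(4-methoxybenzoyloxy)-8α,9α-epoxy-4β-hydroxy compound | COc1ccc(C(=O)O[C@@H]2C[C@]3(C)O[C@@H]3C[C@]3(C)[C@H](OC(C)=O)C[C@](O)(C(C)C)[C@@H]23)cc1 | target

**Step count**

Total step count: 22. Longest linear sequence: 22 steps, from 1 to 34.

**Steps most likely to fail**

Step 14 (anodic closure of ring B). Methanol capture of the radical cation and loss of the silyl groups back to the diketone may outrun the slow seven-membered ring closure, or two molecules may couple. The fallback uses known chemistry, ring-closing metathesis at C7=C8; it sets out from lactone aldehyde 12 and comes back at dione 23. Vinylmagnesium bromide would add to the aldehyde of 12 to give vinyl carbinol F1, which is silylated (Me3SiCl, imidazole) to trimethylsilyl ether F2. Lactone opening as in step 10 gives hydroxy Weinreb amide F3 and then triisopropylsilyl ether F4, and isopropenylmagnesium bromide converts this into dienone F5. The second-generation Hoveyda–Grubbs catalyst (toluene, 80 °C) should close ring B as cycloheptenone F6 with loss of ethylene. Hydrogenation over Pd/C gives saturated ketone F7, mild acidic methanolysis frees carbinol F8, and Dess–Martin oxidation gives 23 as its C8 epimers.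

Step 7 (tethered conjugate addition). The addition may revert at the crowded, fully substituted C1, and the aldehyde enolate may expel the C4 silyloxy group. The fallback is a radical cyclisation under neutral conditions (Ueno–Stork); it sets out from hydroxy enal 8 and comes back at lactone aldehyde 12. Ethyl vinyl ether and N-bromosuccinimide would convert 8 into bromoacetal F9. Bu3SnH with AIBN (benzene, 80 °C) should cyclise the alkyl radical 5-exo-trig onto C1 from the α face to give bicyclic ethyl acetal F10, whose C5 aldehyde is equilibrated with Et3N. PPTS in aqueous acetone hydrolyses the acetal to lactol F11, and Ag2CO3 on Celite oxidises the lactol to 12.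

Step 1 (allylic oxidation). Oxidation may also take place at the methyl group or with allylic transposition; the latter would lower the enantiomeric purity, because the transposed enone is the mirror image of 3. The β-hydroxy enone may also dehydrate and aromatise. The fallback oxygenates C2 after the ring contraction; it sets out from 1 and comes back at malonate 10. Compound 1 would be silylated to triethylsilyl ether F12; ozonolysis gives keto aldehyde F13 and aldol condensation as in step 4 gives enal F14. t-BuMe2SiOTf with Et3N removes a C2 proton to give silyl dienol ether F15, and vinylogous Rubottom oxidation with dimethyldioxirane hydroxylates C2. The 2α-alcohol so formed is compound 8 and is acylated as in step 6; the 2β-epimer F16 is esterified with methyl hydrogen malonate under Mitsunobu conditions with inversion, so both epimers converge on 10.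

Further compounds
F1 | step 14 | vinyl carbinol lactone (5β-CH(OH)CH=CH2, C6 epimers) | C=CC(O)[C@@H]1[C@@](O[Si](CC)(CC)CC)(C(C)C)C[C@H]2OC(=O)C[C@@]12C
F2 | step 14 | trimethylsilyl ether of F1 | C=CC(O[Si](C)(C)C)[C@@H]1[C@@](O[Si](CC)(CC)CC)(C(C)C)C[C@H]2OC(=O)C[C@@]12C
F3 | step 14 | hydroxy Weinreb amide with 5β-CH(OSiMe3)CH=CH2 | CON(C)C(=O)C[C@]1(C)[C@H](O)C[C@](O[Si](CC)(CC)CC)(C(C)C)[C@H]1C(C=C)O[Si](C)(C)C
F4 | step 14 | triisopropylsilyl ether of F3 | CON(C)C(=O)C[C@]1(C)[C@H](O[Si](C(C)C)(C(C)C)C(C)C)C[C@](O[Si](CC)(CC)CC)(C(C)C)[C@H]1C(C=C)O[Si](C)(C)C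
F5 | step 14 | dienone (isopropenyl ketone on C10, vinyl carbinol silyl ether on C5) | CC(=C)C(=O)C[C@]1(C)[C@H](O[Si](C(C)C)(C(C)C)C(C)C)C[C@](O[Si](CC)(CC)CC)(C(C)C)[C@H]1C(C=C)O[Si](C)(C)C
F6 | step 14 | ring-B cycloheptenone (C7=C8, C9=O, 6-OSiMe3) | C[Si](C)(C)OC1C=C(C)C(=O)C[C@]2(C)[C@H](O[Si](C(C)C)(C(C)C)C(C)C)C[C@](O[Si](CC)(CC)CC)(C(C)C)[C@@H]12
F7 | step 14 | saturated ring-B 9-ketone with 6-OSiMe3 | C[Si](C)(C)OC1CC(C)C(=O)C[C@]2(C)[C@H](O[Si](C(C)C)(C(C)C)C(C)C)C[C@](O[Si](CC)(CC)CC)(C(C)C)[C@@H]12
F8 | step 14 | ring-B 6-hydroxy-9-ketone | OC1CC(C)C(=O)C[C@]2(C)[C@H](O[Si](C(C)C)(C(C)C)C(C)C)C[C@](O[Si](CC)(CC)CC)(C(C)C)[C@@H]12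
F9 | step 7 | bromoacetal of 8 (2-bromo-1-ethoxyethyl ether at O-2) | CC1=C(C=O)[C@@](O[Si](CC)(CC)CC)(C(C)C)C[C@H]1OC(CBr)OCC
F10 | step 7 | cis-fused bicyclic ethyl acetal aldehyde | O=C[C@@H]1[C@@](O[Si](CC)(CC)CC)(C(C)C)C[C@H]2OC(OCC)C[C@@]12C
F11 | step 7 | cis-fused lactol aldehyde | O=C[C@@H]1[C@@](O[Si](CC)(CC)CC)(C(C)C)C[C@H]2OC(O)C[C@@]12C
F12 | step 1 | triethylsilyl ether of 1 | CC1=CC[C@@](O[Si](CC)(CC)CC)(C(C)C)CC1
F13 | step 1 | (R)-3-isopropyl-6-oxo-3-(triethylsilyloxy)heptanal | CC(=O)CC[C@](O[Si](CC)(CC)CC)(C(C)C)CC=O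
F14 | step 1 | (S)-5-isopropyl-2-methyl-5-(triethylsilyloxy)cyclopent-1-ene-1-carbaldehyde | CC1=C(C=O)[C@@](O[Si](CC)(CC)CC)(C(C)C)CC1
F15 | step 1 | tert-butyldimethylsilyl dienol ether of F14 (C1=C2 and C5=C6) | CC1=CC[C@](O[Si](CC)(CC)CC)(C(C)C)C1=CO[Si](C)(C)C(C)(C)C
F16 | step 1 | 2β-hydroxy epimer of 8 | CC1=C(C=O)[C@@](O[Si](CC)(CC)CC)(C(C)C)C[C@@H]1O
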